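Ring A is disconnected by a Danheiser benzannulation. C6 and C7 come from a prenyl-bearing siloxyalkyne, while C5, C8, C8a and C4a come from a cyclobutenone already fused to pyran ring C. The step exploits that ring A is a phloroglucinol with three unlike oxygens (O1 on C8a, 5-OH, 7-OH) and prenyl on C6, para to C8a. One thermal cascade forms C5–C6, C7–C8 and C4a–C5, aromatises ring A and leaves the three oxygens distinguishable. The precursor is a (3R,4S)-2-oxabicyclo[4.2.0]oct-1(8)-en-7-one, a 3-alkoxycyclobutenone carrying C2 and C3 of the flavan. It is closed by alkoxy exchange on a robust 3-ethoxycyclobutenone, so no ethynyl ether is handled.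

Key step: step 13

Remark: flavan numbering (O1, C2, C3, C4, C4a, C5–C8, C8a) is used for all intermediates, and Ar = 3,4-bis(triisopropylsilyloxy)phenyl. Centres that are erased on aromatisation (C4a in 16–18 and 27, C8 in 25) form as mixtures and are drawn without configuration.

Step 1
Reactants: 1 3,4-dihydroxybenzaldehyde
Product: 2 3,4-bis(triisopropylsilyloxy)benzaldehyde
Conditions: TIPSCl (2.4 equiv), imidazole, DMAP (cat.), DMF, rt
Reagents that add atoms: chlorotriisopropylsilane, CC(C)[Si](Cl)(C(C)C)C(C)C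
Why: Imidazole-promoted silylation of phenols; aryl TIPS ethers withstand Grignard reagents, alkoxides, perborate and 110 °C and leave with fluoride, so the end game needs no acid that could cyclise the o-prenylphenol to a dimethylchroman.

Step 2
Reactants: 2 3,4-bis(triisopropylsilyloxy)benzaldehyde; 3 vinylmagnesium bromide
Product: 4 rac-1-Ar-prop-2-en-1-ol
Conditions: THF, −78 → 0 °C; then sat. aq NH4Cl
Reagents that add atoms: vinylmagnesium bromide (3), C=C[Mg]Br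
Why: Grignard 1,2-addition to the aldehyde forms C2–C3 and gives the racemic secondary allylic alcohol needed for the resolution.

Step 3
Reactants: 4 rac-1-Ar-prop-2-en-1-ol
Product: 5 (R)-Ar[(S)-oxiran-2-yl]methanol (anti epoxy alcohol)
Conditions: Ti(OiPr)4 (15 mol %), D-(−)-DIPT (20 mol %), t-BuOOH (0.45 equiv, decane), 4 Å MS, CH2Cl2, −20 °C
Reagents that add atoms: tert-butyl hydroperoxide, CC(C)(C)OO
Why: Sharpless kinetic resolution by asymmetric epoxidation, in which D-(−)-DIPT makes (S)-4 the fast enantiomer and delivers oxygen to the face that gives the anti (erythro) epoxy alcohol, so C2 (R) is selected and C3 (S) is created under reagent control while (R)-4 stays unreacted and is separated; because both C–O bonds are kept to the end, the anti O1/O3 relation is the one that maps onto the 2,3-trans flavan.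

Step 4
Reactants: 5 (R)-Ar[(S)-oxiran-2-yl]methanol
Product: 6 {(R)-Ar[(S)-oxiran-2-yl]methoxy}triethylsilane
Conditions: TESCl, imidazole, CH2Cl2, 0 °C
Reagents that add atoms: chlorotriethylsilane, CC[Si](Cl)(CC)CC
Why: Silylation under weakly basic conditions avoids Payne rearrangement and marks O1 with the only group in the molecule that mild acid will remove later.

Step 5
Reactants: 6 {(R)-Ar[(S)-oxiran-2-yl]methoxy}triethylsilane; 3 vinylmagnesium bromide
Product: 7 (1R,2S)-1-Ar-1-(triethylsilyloxy)pent-4-en-2-ol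
Conditions: CuI (20 mol %), THF, −40 → −20 °C; cold quench with sat. aq NH4Cl
Reagents that add atoms: vinylmagnesium bromide (3), C=C[Mg]Br
Why: Copper-catalysed Grignard opening of a terminal epoxide (SN2 at unhindered C4) brings in C4a and C5, leaves the C3–O bond and its configuration untouched and frees O3 alone, and the cold quench of the magnesium alkoxide guards against 1,2-silyl migration.

Step 6
Reactants: 7 (1R,2S)-1-Ar-1-(triethylsilyloxy)pent-4-en-2-ol
Product: 8 (1R,2S)-1-Ar-2-(tert-butyldimethylsilyloxy)-1-(triethylsilyloxy)pent-4-ene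
Conditions: TBSOTf, 2,6-lutidine, CH2Cl2, −78 → 0 °C
Reagents that add atoms: tert-butyldimethylsilyl triflate, CC(C)(C)[Si](C)(C)OS(=O)(=O)C(F)(F)F
Why: Silyl triflate/lutidine silylation handles the hindered secondary alcohol and completes the O1 (TES, labile) versus O3 (TBS, lasting) differentiation.

Step 7
Reactants: 8 (1R,2S)-1-Ar-2-(tert-butyldimethylsilyloxy)-1-(triethylsilyloxy)pent-4-ene
Product: 10 (4S,5R)-5-Ar-4-(tert-butyldimethylsilyloxy)-5-(triethylsilyloxy)pentan-1-ol, via B-alkyl-9-BBN adduct 9 (not isolated)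
Conditions: 9-BBN, THF, 0 °C → rt; then NaBO3·4H2O, THF/H2O, rt
Reagents that add atoms: sodium perborate, [Na+].[Na+].O[B-]1(O)OO[B-](O)(O)OO1
Why: Brown hydroboration–oxidation, in which 9-BBN adds anti-Markovnikov to the only alkene and perborate oxidises the C–B bond mildly enough for all silyl ethers.

Step 8
Reactants: 10 (4S,5R)-5-Ar-4-(tert-butyldimethylsilyloxy)-5-(triethylsilyloxy)pentan-1-ol
Product: 12 (4S,5R)-5-Ar-4-(tert-butyldimethylsilyloxy)-5-(triethylsilyloxy)pentanoic acid, via aldehyde 11 (not isolated)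
Conditions: TEMPO (20 mol %), PhI(OAc)2 (2.2 equiv), MeCN/pH 7 phosphate buffer, 0 °C → rt
Reagents that add atoms: water, O
Why: Oxoammonium (TEMPO/PhI(OAc)2) oxidation takes the primary alcohol through the aldehyde hydrate to the acid at buffered pH, which the TES ether tolerates.

Step 9
Reactants: 12 (4S,5R)-5-Ar-4-(tert-butyldimethylsilyloxy)-5-(triethylsilyloxy)pentanoic acid; 13 ethoxyacetylene
Product: 16 3-ethoxy-4-[(2S,3R)-3-Ar-2-(tert-butyldimethylsilyloxy)-3-(triethylsilyloxy)propyl]cyclobut-2-en-1-one (C4a epimers), via acid chloride 14 (not isolated), via alkylketene 15 (not isolated)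
Conditions: 1-chloro-N,N,2-trimethylprop-1-en-1-amine, CH2Cl2, 0 °C; then slow addition to 13 (3 equiv), Et3N (1.5 equiv), Et2O, 0 °C → rt
Reagents that add atoms: ethoxyacetylene (13), C#COCC
Why: Ghosez's chloroenamine gives the acid chloride without HCl, Et3N dehydrochlorinates it to the monoalkylketene, and the ketene/ynol ether [2+2] cycloaddition (terminal alkyne carbon to the ketene carbonyl carbon) is the classical entry to 4-substituted 3-ethoxycyclobutenones, here forming C5–C8 and C4a–C8a with an uncontrolled and irrelevant C4a centre.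

Step 10
Reactants: 16 3-ethoxy-4-[(2S,3R)-3-Ar-2-(tert-butyldimethylsilyloxy)-3-(triethylsilyloxy)propyl]cyclobut-2-en-1-one
Product: 18 (3R,4S)-3-Ar-4-(tert-butyldimethylsilyloxy)-2-oxabicyclo[4.2.0]oct-1(8)-en-7-one (C4a epimers), via hydroxy cyclobutenone 17 (not isolated)
Conditions: PPTS (20 mol %), EtOH, 0 °C → rt; evaporate; CH2Cl2 (0.01 M), 5 Å MS, rt
Reagents that add atoms: none
Why: Acid-catalysed ethanolysis removes only the TES group, and the freed benzylic alcohol then displaces ethanol from the vinylogous ester by addition–elimination (vinylogous transesterification, 6-exo-trig at C8a) driven by uptake of ethanol on the sieves; the C2–O1 bond is never broken, so C2 keeps its configuration, and the step makes a benzylic ethynyl ether (prone to [3,3] shift, retro-ene loss and addition of carboxylic acids) unnecessary.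

Step 11
Reactants: 19 4-methylpent-3-enoic acid
Product: 20 ethyl 4-methylpent-3-enoate
Conditions: EtI, K2CO3, DMF, rt
Reagents that add atoms: iodoethane, CCI
Why: SN2 O-alkylation of the carboxylate avoids the acid catalysis that would lactonise this β,γ-unsaturated acid to the γ,γ-dimethylbutyrolactone.

Step 12
Reactants: 20 ethyl 4-methylpent-3-enoate
Product: 23 5-methyl-1-(triisopropylsilyloxy)hex-4-en-1-yne, via dibromo enolate 21 (not isolated), via lithium ynolate 22 (not isolated)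
Conditions: CH2Br2, LiTMP (from TMP + n-BuLi), THF, −78 °C; add 20; n-BuLi, −78 °C → rt; TIPSCl, −78 → 0 °C
Reagents that add atoms: dibromomethane, BrCBr; chlorotriisopropylsilane, CC(C)[Si](Cl)(C(C)C)C(C)C
Why: Kowalski ester homologation, in which LiCHBr2 adds to the ester at −78 °C ahead of enolisation, bromine–lithium exchange on the dibromo enolate triggers a 1,2-shift of the prenyl group to give the ynolate, and the bulky silyl chloride captures it on oxygen.

Step 13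
Reactants: 18 (3R,4S)-3-Ar-4-(tert-butyldimethylsilyloxy)-2-oxabicyclo[4.2.0]oct-1(8)-en-7-one; 23 5-methyl-1-(triisopropylsilyloxy)hex-4-en-1-yne
Product: 28 (2R,3S)-2-Ar-3-(tert-butyldimethylsilyloxy)-6-(3-methylbut-2-enyl)-7-(triisopropylsilyloxy)chroman-5-ol, via vinylketene 24 (not isolated), via alkenylcyclobutenone 25 (not isolated), via dienylketene 26 (not isolated), via cyclohexadienone 27 (not isolated)
Conditions: 23 (1.5 equiv), degassed toluene (0.3 M), sealed tube, 110 °C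
Reagents that add atoms: 5-methyl-1-(triisopropylsilyloxy)hex-4-en-1-yne (23), CC(C)=CCC#CO[Si](C(C)C)(C(C)C)C(C)C
Why: Heat opens the four-membered ring of 18 by conrotatory 4π cleavage of C4a–C5, and because the pyran ring forces C4 to turn outward, both C4a epimers give the same vinylketene 24. The C5=C8 ketene bond adds to the siloxyalkyne in a polar [2+2] step (C5–C6 and C7–C8), adduct 25 opens again (4π, C5–C8) to dienylketene 26, and ring A closes by disrotatory 6π electrocyclisation between C5 and C4a before dienone 27 tautomerises to the phenol. This is the Danheiser benzannulation of a cyclobutenone with a triisopropylsiloxyalkyne, an established resorcinol synthesis applied here to a new, pyran-fused cyclobutenone, and the risk of the route is deliberately placed here. No stereocentre is created, since C4a becomes aromatic and C2 and C3 take part in no bond change. The selectivity needed is the orientation of the alkyne, and polarity secures it: the prenyl-bearing β-carbon of the silyl ynol ether is the nucleophilic end and bonds to the ketene carbonyl carbon C5, so prenyl lands on C6 between 5-OH and 7-OTIPS and para to C8a–O1. The non-polar solvent and the weakly donating silyl ethers on ring B should hold back ionisation of the benzylic C2–O1 bond at this temperature.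

Step 14
Reactants: 28 (2R,3S)-2-Ar-3-(tert-butyldimethylsilyloxy)-6-(3-methylbut-2-enyl)-7-(triisopropylsilyloxy)chroman-5-ol
Product: 29 6-prenylcatechin, (2R,3S)-2-(3,4-dihydroxyphenyl)-6-(3-methylbut-2-enyl)chroman-3,5,7-triol
Conditions: TBAF/AcOH (1:1, 8 equiv), THF, argon, 0 °C → rt
Reagents that add atoms: none
Why: Fluoride-mediated desilylation cleaves all four Si–O bonds in one operation, and the acetic acid buffer keeps the phenols protonated, so the catechol is not air-oxidised, C2 is not epimerised and the o-prenylphenol meets no strong acid.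

Compound list
1 | 3,4-dihydroxybenzaldehyde | O=Cc1ccc(O)c(O)c1 | starting material
2 | 3,4-bis(triisopropylsilyloxy)benzaldehyde | O=Cc1ccc(O[Si](C(C)C)(C(C)C)C(C)C)c(O[Si](C(C)C)(C(C)C)C(C)C)c1 | intermediate
3 | vinylmagnesium bromide | C=C[Mg]Br | starting material
4 | rac-1-[3,4-bis(triisopropylsilyloxy)phenyl]prop-2-en-1-ol | C=CC(O)c1ccc(O[Si](C(C)C)(C(C)C)C(C)C)c(O[Si](C(C)C)(C(C)C)C(C)C)c1 | intermediate
5 | (R)-[3,4-bis(triisopropylsilyloxy)phenyl][(S)-oxiran-2-yl]methanol | C1O[C@@H]1[C@H](O)c2ccc(O[Si](C(C)C)(C(C)C)C(C)C)c(O[Si](C(C)C)(C(C)C)C(C)C)c2 | intermediate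
6 | TES ether of 5 | C1O[C@@H]1[C@H](O[Si](CC)(CC)CC)c2ccc(O[Si](C(C)C)(C(C)C)C(C)C)c(O[Si](C(C)C)(C(C)C)C(C)C)c2 | intermediate
7 | (1R,2S)-1-Ar-1-(triethylsilyloxy)pent-4-en-2-ol | C=CC[C@H](O)[C@H](O[Si](CC)(CC)CC)c1ccc(O[Si](C(C)C)(C(C)C)C(C)C)c(O[Si](C(C)C)(C(C)C)C(C)C)c1 | intermediate
8 | (1R,2S)-1-Ar-2-(TBSO)-1-(TESO)pent-4-ene | C=CC[C@H](O[Si](C)(C)C(C)(C)C)[C@H](O[Si](CC)(CC)CC)c1ccc(O[Si](C(C)C)(C(C)C)C(C)C)c(O[Si](C(C)C)(C(C)C)C(C)C)c1 | intermediate
9 | B-[(4S,5R)-5-Ar-4-(TBSO)-5-(TESO)pentyl]-9-borabicyclo[3.3.1]nonane | B1(CCC[C@H](O[Si](C)(C)C(C)(C)C)[C@H](O[Si](CC)(CC)CC)c2ccc(O[Si](C(C)C)(C(C)C)C(C)C)c(O[Si](C(C)C)(C(C)C)C(C)C)c2)C3CCCC1CCC3 | intermediate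
10 | (4S,5R)-5-Ar-4-(TBSO)-5-(TESO)pentan-1-ol | OCCC[C@H](O[Si](C)(C)C(C)(C)C)[C@H](O[Si](CC)(CC)CC)c1ccc(O[Si](C(C)C)(C(C)C)C(C)C)c(O[Si](C(C)C)(C(C)C)C(C)C)c1 | intermediate
11 | (4S,5R)-5-Ar-4-(TBSO)-5-(TESO)pentanal | O=CCC[C@H](O[Si](C)(C)C(C)(C)C)[C@H](O[Si](CC)(CC)CC)c1ccc(O[Si](C(C)C)(C(C)C)C(C)C)c(O[Si](C(C)C)(C(C)C)C(C)C)c1 | intermediate
12 | (4S,5R)-5-Ar-4-(TBSO)-5-(TESO)pentanoic acid | OC(=O)CC[C@H](O[Si](C)(C)C(C)(C)C)[C@H](O[Si](CC)(CC)CC)c1ccc(O[Si](C(C)C)(C(C)C)C(C)C)c(O[Si](C(C)C)(C(C)C)C(C)C)c1 | intermediate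
13 | ethoxyacetylene | C#COCC | starting material
14 | (4S,5R)-5-Ar-4-(TBSO)-5-(TESO)pentanoyl chloride | ClC(=O)CC[C@H](O[Si](C)(C)C(C)(C)C)[C@H](O[Si](CC)(CC)CC)c1ccc(O[Si](C(C)C)(C(C)C)C(C)C)c(O[Si](C(C)C)(C(C)C)C(C)C)c1 | intermediate
15 | (4S,5R)-5-Ar-4-(TBSO)-5-(TESO)pent-1-en-1-one (monoalkylketene) | O=C=CC[C@H](O[Si](C)(C)C(C)(C)C)[C@H](O[Si](CC)(CC)CC)c1ccc(O[Si](C(C)C)(C(C)C)C(C)C)c(O[Si](C(C)C)(C(C)C)C(C)C)c1 | intermediate
16 | 3-ethoxy-4-[(2S,3R)-3-Ar-2-(TBSO)-3-(TESO)propyl]cyclobut-2-en-1-one | CCOC1=CC(=O)C1C[C@H](O[Si](C)(C)C(C)(C)C)[C@H](O[Si](CC)(CC)CC)c2ccc(O[Si](C(C)C)(C(C)C)C(C)C)c(O[Si](C(C)C)(C(C)C)C(C)C)c2 | intermediate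
17 | 3-ethoxy-4-[(2S,3R)-3-Ar-2-(TBSO)-3-hydroxypropyl]cyclobut-2-en-1-one | CCOC1=CC(=O)C1C[C@H](O[Si](C)(C)C(C)(C)C)[C@H](O)c2ccc(O[Si](C(C)C)(C(C)C)C(C)C)c(O[Si](C(C)C)(C(C)C)C(C)C)c2 | intermediate
18 | (3R,4S)-3-Ar-4-(TBSO)-2-oxabicyclo[4.2.0]oct-1(8)-en-7-one | O=C1C=C2O[C@H](c3ccc(O[Si](C(C)C)(C(C)C)C(C)C)c(O[Si](C(C)C)(C(C)C)C(C)C)c3)[C@@H](O[Si](C)(C)C(C)(C)C)CC12 | intermediate
19 | 4-methylpent-3-enoic acid | CC(C)=CCC(=O)O | starting material
20 | ethyl 4-methylpent-3-enoate | CC(C)=CCC(=O)OCC | intermediate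
21 | lithium 1,1-dibromo-5-methylhexa-1,4-dien-2-olate | [Li+].CC(C)=CCC([O-])=C(Br)Br | intermediate
22 | lithium 5-methylhex-4-en-1-yn-1-olate | [Li+].CC(C)=CCC#C[O-] | intermediate
23 | 5-methyl-1-(triisopropylsilyloxy)hex-4-en-1-yne | CC(C)=CCC#CO[Si](C(C)C)(C(C)C)C(C)C | intermediate
24 | 2-[(2R,3S)-2-Ar-3-(TBSO)-3,4-dihydro-2H-pyran-6-yl]ethenone (vinylketene) | O=C=CC1=CC[C@H](O[Si](C)(C)C(C)(C)C)[C@@H](c2ccc(O[Si](C(C)C)(C(C)C)C(C)C)c(O[Si](C(C)C)(C(C)C)C(C)C)c2)O1 | intermediate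
25 | 4-[(2R,3S)-2-Ar-3-(TBSO)-3,4-dihydro-2H-pyran-6-yl]-2-prenyl-3-(TIPSO)cyclobut-2-en-1-one | O=C1C(CC=C(C)C)=C(O[Si](C(C)C)(C(C)C)C(C)C)C1C2=CC[C@H](O[Si](C)(C)C(C)(C)C)[C@@H](c3ccc(O[Si](C(C)C)(C(C)C)C(C)C)c(O[Si](C(C)C)(C(C)C)C(C)C)c3)O2 | intermediate
26 | dienylketene, ketene carbon C5, C6 prenyl, C7 OTIPS, C6 and C8a cis on C7=C8 | O=C=C(CC=C(C)C)/C(O[Si](C(C)C)(C(C)C)C(C)C)=C\C1=CC[C@H](O[Si](C)(C)C(C)(C)C)[C@@H](c2ccc(O[Si](C(C)C)(C(C)C)C(C)C)c(O[Si](C(C)C)(C(C)C)C(C)C)c2)O1 | intermediate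
27 | 4a-H cyclohexa-2,4-dienone tautomer of 28 | O=C1C(CC=C(C)C)=C(O[Si](C(C)C)(C(C)C)C(C)C)C=C2O[C@H](c3ccc(O[Si](C(C)C)(C(C)C)C(C)C)c(O[Si](C(C)C)(C(C)C)C(C)C)c3)[C@@H](O[Si](C)(C)C(C)(C)C)CC12 | intermediate
28 | 3',4',7-tri-O-TIPS 3-O-TBS 6-prenylcatechin | CC(C)=CCc1c(O[Si](C(C)C)(C(C)C)C(C)C)cc2c(c1O)C[C@H](O[Si](C)(C)C(C)(C)C)[C@@H](c3ccc(O[Si](C(C)C)(C(C)C)C(C)C)c(O[Si](C(C)C)(C(C)C)C(C)C)c3)O2 | intermediate
29 | 6-prenylcatechin (2R,3S) | CC(C)=CCc1c(O)cc2c(c1O)C[C@H](O)[C@@H](c1ccc(O)c(O)c1)O2 | target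

Total step count: 14. Longest linear sequence: 12 (steps 1–10, 13, 14).

Steps most likely to fail

Step 13. The donor-stabilised, ring-fused cyclobutenone may open only at temperatures where the siloxyalkyne degrades or the benzylic C2–O1 bond ionises. The vinylketene may also self-condense faster than it adds to the alkyne.
Fallback, from 12 back to 28: the same vinylketene 24 is generated photochemically at room temperature, using the diazo-ketone variant of the benzannulation.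
- CSA in CH2Cl2/MeOH removes the TES group of 12, and O1 lactonises onto the carboxyl group to give δ-lactone F1. Its former carboxyl carbon now plays the part of C8a.
- KHMDS and diphenyl chlorophosphate give ketene acetal phosphate F2.
- Stille coupling with tributyl(1-ethoxyvinyl)stannane (Pd(PPh3)4, LiCl, THF) gives ethoxydiene F3.
- Cold dilute acid hydrolyses the acyclic enol ether of F3 to methyl ketone F4.
- LiHMDS and CF3CO2CH2CF3 give trifluoroacetyl diketone F5.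
- Detrifluoroacetylative diazo transfer (MsN3, Et3N, H2O, MeCN) gives diazo ketone F6.
- Irradiation of F6 with 23 (photo-Wolff rearrangement to 24), then warming to about 80 °C, should carry 24 through 25–27 to 28.

Step 10. Under the equilibrating acid, adventitious water may hydrolyse the vinylogous ester. The ring double bond may migrate from C8=C8a into the ring fusion (C4a=C8a), or the closure may stall.
Fallback, from 16 back to 29: the migration is accepted and used.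
- Cold dilute HCl in THF cleaves both the enol ether and the TES ether of 16 to the enolised cyclobutane-1,3-dione F7.
- Acid-catalysed dehydrative enol etherification of this 1,3-dione with its own benzylic alcohol (PPTS, benzene, 5 Å MS) gives the ring-fusion isomer F8, a 4-unsubstituted 2,3-disubstituted cyclobutenone.
- Benzannulation of F8 with 23 turns its ring CH2 into C8 and its carbonyl carbon into C7. The alkyne carbons become C6 (prenyl) and C5 (OTIPS), giving the 5-O-TIPS 7-hydroxy isomer F9.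
- Prenyl again lies between two oxygens and para to C8a, so the conditions of step 14 convert F9 into 29.

Step 9. The γ-silyloxy oxygen may attack the acid chloride, causing lactonisation with loss of silyl chloride. The monoalkylketene may dimerise, or the amine hydrochloride may consume the ynol ether.
Fallback, from 8 back to 16: ketene 15 is generated by photochemical Wolff rearrangement under neutral, salt-free conditions.
- Lemieux–Johnson cleavage of 8 (OsO4 cat., NaIO4, 2,6-lutidine) gives aldehyde F10.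
- Pinnick oxidation gives acid F11.
- Isobutyl chloroformate and N-methylmorpholine give mixed anhydride F12.
- Diazomethane gives diazo ketone F13.
- Irradiation through Pyrex (CH2Cl2, 0 °C) in the presence of 13 gives 15 and then 16.

Further compounds
F1 | step 13 | (5S,6R)-6-Ar-5-(TBSO)tetrahydropyran-2-one | O=C1CC[C@H](O[Si](C)(C)C(C)(C)C)[C@@H](c2ccc(O[Si](C(C)C)(C(C)C)C(C)C)c(O[Si](C(C)C)(C(C)C)C(C)C)c2)O1
F2 | step 13 | (2R,3S)-2-Ar-3-(TBSO)-3,4-dihydro-2H-pyran-6-yl diphenyl phosphate | O=P(Oc1ccccc1)(Oc1ccccc1)OC1=CC[C@H](O[Si](C)(C)C(C)(C)C)[C@@H](c2ccc(O[Si](C(C)C)(C(C)C)C(C)C)c(O[Si](C(C)C)(C(C)C)C(C)C)c2)O1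
F3 | step 13 | (2R,3S)-2-Ar-3-(TBSO)-6-(1-ethoxyvinyl)-3,4-dihydro-2H-pyran | C=C(OCC)C1=CC[C@H](O[Si](C)(C)C(C)(C)C)[C@@H](c2ccc(O[Si](C(C)C)(C(C)C)C(C)C)c(O[Si](C(C)C)(C(C)C)C(C)C)c2)O1
F4 | step 13 | 1-[(2R,3S)-2-Ar-3-(TBSO)-3,4-dihydro-2H-pyran-6-yl]ethanone | CC(=O)C1=CC[C@H](O[Si](C)(C)C(C)(C)C)[C@@H](c2ccc(O[Si](C(C)C)(C(C)C)C(C)C)c(O[Si](C(C)C)(C(C)C)C(C)C)c2)O1
F5 | step 13 | 4,4,4-trifluoro-1-[(2R,3S)-2-Ar-3-(TBSO)-3,4-dihydro-2H-pyran-6-yl]butane-1,3-dione | O=C(CC(=O)C(F)(F)F)C1=CC[C@H](O[Si](C)(C)C(C)(C)C)[C@@H](c2ccc(O[Si](C(C)C)(C(C)C)C(C)C)c(O[Si](C(C)C)(C(C)C)C(C)C)c2)O1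
F6 | step 13 | 2-diazo-1-[(2R,3S)-2-Ar-3-(TBSO)-3,4-dihydro-2H-pyran-6-yl]ethanone | [N-]=[N+]=CC(=O)C1=CC[C@H](O[Si](C)(C)C(C)(C)C)[C@@H](c2ccc(O[Si](C(C)C)(C(C)C)C(C)C)c(O[Si](C(C)C)(C(C)C)C(C)C)c2)O1
F7 | step 10 | 3-hydroxy-2-[(2S,3R)-3-Ar-2-(TBSO)-3-hydroxypropyl]cyclobut-2-en-1-one | O=C1CC(O)=C1C[C@H](O[Si](C)(C)C(C)(C)C)[C@H](O)c2ccc(O[Si](C(C)C)(C(C)C)C(C)C)c(O[Si](C(C)C)(C(C)C)C(C)C)c2
F8 | step 10 | (3R,4S)-3-Ar-4-(TBSO)-2-oxabicyclo[4.2.0]oct-1(6)-en-7-one | O=C1CC2=C1C[C@H](O[Si](C)(C)C(C)(C)C)[C@@H](c3ccc(O[Si](C(C)C)(C(C)C)C(C)C)c(O[Si](C(C)C)(C(C)C)C(C)C)c3)O2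
F9 | step 10 | (2R,3S)-2-Ar-3-(TBSO)-6-prenyl-5-(TIPSO)chroman-7-ol | CC(C)=CCc1c(O)cc2c(c1O[Si](C(C)C)(C(C)C)C(C)C)C[C@H](O[Si](C)(C)C(C)(C)C)[C@@H](c3ccc(O[Si](C(C)C)(C(C)C)C(C)C)c(O[Si](C(C)C)(C(C)C)C(C)C)c3)O2
F10 | step 9 | (3S,4R)-4-Ar-3-(TBSO)-4-(TESO)butanal | O=CC[C@H](O[Si](C)(C)C(C)(C)C)[C@H](O[Si](CC)(CC)CC)c1ccc(O[Si](C(C)C)(C(C)C)C(C)C)c(O[Si](C(C)C)(C(C)C)C(C)C)c1
F11 | step 9 | (3S,4R)-4-Ar-3-(TBSO)-4-(TESO)butanoic acid | OC(=O)C[C@H](O[Si](C)(C)C(C)(C)C)[C@H](O[Si](CC)(CC)CC)c1ccc(O[Si](C(C)C)(C(C)C)C(C)C)c(O[Si](C(C)C)(C(C)C)C(C)C)c1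
F12 | step 9 | (3S,4R)-4-Ar-3-(TBSO)-4-(TESO)butanoic isobutyl carbonic anhydride | CC(C)COC(=O)OC(=O)C[C@H](O[Si](C)(C)C(C)(C)C)[C@H](O[Si](CC)(CC)CC)c1ccc(O[Si](C(C)C)(C(C)C)C(C)C)c(O[Si](C(C)C)(C(C)C)C(C)C)c1
F13 | step 9 | (4S,5R)-5-Ar-1-diazo-4-(TBSO)-5-(TESO)pentan-2-one | [N-]=[N+]=CC(=O)C[C@H](O[Si](C)(C)C(C)(C)C)[C@H](O[Si](CC)(CC)CC)c1ccc(O[Si](C(C)C)(C(C)C)C(C)C)c(O[Si](C(C)C)(C(C)C)C(C)C)c1
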